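## Structural features

The target is a C26 meroterpenoid. A 6-hydroxy-2H-chromene (benzene ring fused through C4a and C8a to a pyran ring with a C3=C4 styrene-type alkene) carries at C2 a methyl group and the chain CH2–CH2–CH=C(CH3)–CH2–CH2, which ends at C1 of ring A, a 2,6,6-trimethylcyclohex-2-ene. There are two stereocentres, both S: the quaternary, oxygen-bearing C2 of the pyran and the allylic CH (C1) of ring A. Six chain atoms separate them, so neither can steer the other and each needs its own absolute control; the tether also holds one E-trisubstituted alkene. The fragile functions are three. The phenol para to the ring oxygen is easily oxidised. The tertiary allylic aryl ether C2–O1 ionises under acid (ring opening, racemisation) and, with the conjugated C3=C4 bond, is open to strong electron donors. The ring-A alkene would erase the ring-A stereocentre if acid moved it to the tetrasubstituted position. The real difficulty is the ring-A centre, a lone tertiary C–H between a quaternary C(CH3)2 carbon and a C(CH3)=CH alkene with no heteroatom to direct a reagent, whereas C2 maps onto a chiral-pool tertiary allylic alcohol. Ring A is a geranyl unit folded head to tail: the bond between its C(CH3)2 carbon (C6) and the CH stereocentre (C1), together with the C2=C3 ring alkene, is what forms when the terminal alkene of a geranyl chain is protonated and the inner alkene closes onto the cation. The key step exploits this and leaves a sulfonylmethyl group on C1 as the handle for joining the chain. The benzene ring (O1 on C8a para to the C6 hydroxyl, C4 on C4a) corresponds to a 1,2-dihalo-4-oxybenzene whose two halogens can be addressed in turn.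

## Logic of the disconnections

17 ⇒ 16. The O–Si bond of a silyl ether on the C6 oxygen is cut first. The phenol is the most oxidation-prone function and would be deprotonated by every base used earlier, so it stays masked to the end. Nothing is gained in skeleton, but all earlier steps become compatible. The forward step must free the phenol without strong acid or base.

16 ⇒ 15 ⇒ 5 + 13. The bond between the two methylene carbons that link ring A to the trisubstituted alkene is cut, after a phenylsulfonyl group is placed back on the methylene next to ring A. It is the one tether bond with a carbanion-stabilising position on one side and an allylic, leaving-group-bearing position on the other. The cut gives a C10 ring-A half and a C16 chromene half, each with one stereocentre, so the two remote centres are made separately. The forward steps demand SN2 alkylation of the hindered lithiated species 14 by a primary allylic bromide with the E geometry kept, and later removal of sulfur by electron transfer without harm to the chromene.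

13 ⇒ 12 ⇒ 11. The C–Br bond goes back to a C–O bond and this to a C–H bond of the E-methyl group at the chain end of 11. A dimethyl-substituted alkene terminus is what an ene-type allylic oxidation attacks at the E-methyl, so the alkene geometry of the target comes from reagent selectivity and not from an olefination. 11 then has only the carbons of the chiral-pool unit and the arene. The oxidation must touch that methyl alone; the ring alkene of 11 has no allylic hydrogen.

11 ⇒ 10. The pyran is opened at O1–C8a. Cutting the aryl–oxygen bond and not the alkyl–oxygen bond leaves the tertiary C2–O bond, and so the stereocentre, untouched in both directions. The result is an acyclic tertiary alcohol with an ortho-bromoaryl group on a Z-alkene. The forward step is a metal-catalysed coupling of a tertiary alkoxide with an aryl bromide, possible only from the Z isomer.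

10 ⇒ 9 ⇒ 7 + 8. The Z-alkene is traced to its E isomer and this is cut at C4–C4a. An arylation of a monosubstituted alkene gives the E-styrene directly, and 8 supplies C2 with its methyl group, its oxygen and the whole prenyl-ended arm in the right absolute configuration. The forward steps demand reaction at C–I with C–Br kept, then a contra-thermodynamic E-to-Z isomerisation.

7 ⇒ 6. The O–Si bond is cut to the commercial dihalophenol. The silyl group must be bulky enough to survive carbonate bases, an organolithium and an amalgam.

5 ⇒ 4. The ring-A bond between the C(CH3)2 carbon and the CH stereocentre is cut, and the ring alkene is traced to the cation left by that closure. This removes the ring and the stereocentre in one operation and leads to an achiral, acyclic C10 chain. The forward step needs an acid that protonates only the terminal alkene, discriminates the two mirror-image chair folds and ends by loss of a ring CH2 proton.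

4 ⇒ 2 + 3, 2 ⇒ 1. The C–S bond and then the C–Br bond are cut, which leads to two commodity materials. The forward steps are SN2 reactions at a primary allylic carbon that must not scramble the E-alkene.

## Other disconnections considered

Alternative 1: The cut is C4–C4a, the bond between the styrene carbon and the benzene ring. In the forward sense the aryl propargyl ether A2 (the 4-(triisopropylsilyloxy)phenyl ether of an (S)-tertiary propargylic carbinol with a 2-silyloxyethyl arm) would be treated with the monovalent gold complex Ph3PAuNTf2. The activated terminal alkyne carbon would be attacked 6-endo-dig by the arene carbon ortho to the ether oxygen, and protodeauration would give chromene A1.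
- In its favour: the closure is a neutral, catalytic isomerisation; the two ortho positions are equivalent; the alkene is born cis inside the ring; and the C2–O bond is not touched.
- Against it: A2 would need an enantioselective alkynylation of a methyl alkyl ketone and an etherification of a tertiary alkoxide without ionisation, and cationic gold can ionise tertiary propargylic ethers. A1 also has only two chain carbons, so iodide A3 would have to be joined by an sp3–sp2 coupling to vinyl iodide A4, whose E geometry would need a separate carbometalation sequence.
- Structure: the chosen plan takes C2 from 8 and the E-alkene from a prenyl terminus, and both are stronger than what A2 and A4 offer.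
- Mechanism: the gold closure is the equal or the better of steps 5 to 7, one operation in place of three and no isomerisation.
- Step economy: the alternative is longer overall, and it gives no answer for ring A, so step 3 or an equivalent would still be needed.

Alternative 2: The cuts are the two bonds that flank the central C5 unit. Lithiated 5 would displace chloride from A6, and in the same flask the zerovalent palladium complex Pd(PPh3)4 would ionise the allylic acetate so that the sodium enolate of A7 attacks the unhindered allyl terminus to give A5.
- In its favour: it uses 5 in the same carbanion role, so the two plans are equal on the key step. The E-alkene comes ready-made in A6, which is better than the oxidation and bromination of steps 8 and 9. Sulfur could be removed at the stage of ketone A8, before any chromene exists, which is also better.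
- Against it: the chain ends in the methyl ketone A8, so C2 would have to be created by an enantioselective addition to a carbonyl group flanked by CH3 and CH2, and a chromene would still have to be annulated. The lithiated sulfone could also attack the acetate carbonyl.
- Structure: the chosen plan is stronger, because the tertiary ether centre is bought.
- Mechanism: the alternative is stronger on the reductive step and weaker on stereocontrol at C2.
- Step economy: the three-component union is more convergent, but dealkoxycarbonylation, desulfonylation, creation of C2 and ring formation make the whole longer.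

Alternative 3: The cut is O1–C8a, made last on the complete chain. The Z-configured bromoaryl carbinol A10 would be treated with Pd(OAc)2, a di-tert-butylbiarylphosphine and Cs2CO3 to close the pyran and give A9, the tert-butyldimethylsilyl ether of the target.
- In its favour: the closing reaction is the same type as step 7, so it is equal on mechanism and on safety for C2. Sulfur would be removed before arene and pyran are present, which is better than step 11, and the allylic oxidation would run on 8 itself, a simpler substrate than 11.
- Against it: the fragments are joined early, so the Heck reaction, the isomerisation and the etherification all run on material that contains the product of the key step, and each must be selective in a triene.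
- Structure: equal, same building blocks and same bonds.
- Mechanism: better chemoselectivity in the reduction.
- Step economy: equal step count, but less convergent, since the most valuable intermediate is exposed to the three least predictable operations. This ordering is kept as the fallback for step 11.

Key step: step 3

Remarks on the chemistry (assumptions):
- The (R)-ligand is assigned to (S)-5 by analogy with related proton-initiated closures; the sense is not secured for a sulfone, and the (S)-ligand would be used if it proves opposite.
- The ligand of step 3 is a recoverable reagent, made in one O-alkylation of (R)-1,1'-bi-2-naphthol with 2-fluorobenzyl bromide, and is not counted as a step.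
- Commercial 8 is taken to be of high enantiomeric purity, because its carbinol centre becomes C2 unchanged.

## Route

Step 1
Reactants: 1 geraniol [(2E)-3,7-dimethylocta-2,6-dien-1-ol]
Product: 2 geranyl bromide [(2E)-1-bromo-3,7-dimethylocta-2,6-diene]
Conditions: PBr3 (0.4 equiv), pyridine (cat.), Et2O, −10 °C
Reagents that add atoms: phosphorus tribromide, BrP(Br)Br
Why: The primary allylic alcohol is activated as a phosphite ester and displaced by bromide (SN2); at low temperature in ether the E-alkene and the position of the double bond are kept, and the crude bromide is used at once.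

Step 2
Reactants: 2 geranyl bromide; 3 sodium benzenesulfinate
Product: 4 geranyl phenyl sulfone [{[(2E)-3,7-dimethylocta-2,6-dien-1-yl]sulfonyl}benzene]
Conditions: DMF, 20 °C
Reagents that add atoms: none
Why: SN2 S-alkylation of the sulfinate by the soft primary allylic bromide in a dipolar aprotic solvent, the standard preparation of allylic sulfones; the E geometry is not touched.

Step 3
Reactants: 4 geranyl phenyl sulfone
Product: 5 (S)-α-cyclogeranyl phenyl sulfone [({[(1S)-2,6,6-trimethylcyclohex-2-en-1-yl]methyl}sulfonyl)benzene]
Conditions: SnCl4 (2 equiv), (R)-2-(2-fluorobenzyloxy)-2'-hydroxy-1,1'-binaphthyl (2.2 equiv), toluene, −78 °C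
Reagents that add atoms: none
Why: Proposed new method: coordination of SnCl4 to the binaphthol makes its remaining O–H a strong, chirally encumbered proton donor, which should protonate the electron-rich terminal alkene C6=C7 of 4 while the C2=C3 alkene, folded beneath it in a chair-like array, bonds to C7 from the opposite face, so that proton transfer and C2–C7 bond formation occur inside one chiral contact ion pair; the closest known reaction types are the racemic protic-acid closure of geranyl sulfones to α-cyclogeranyl sulfones and the tin tetrachloride–binaphthol proton-initiated cyclisations of geranyl ethers and higher polyenes. Ring A closes 6-endo-trig with respect to the attacking alkene, both of whose carbons end in the ring, and the tertiary cation at C3 then loses a proton from the ring CH2 (C4) to give the endocyclic alkene. The only new stereocentre, the ring CH (former C2), is set by reagent control: the chiral tin binaphtholate counter-ion selects one of the two mirror-image chair folds and so the face of the C2=C3 alkene that is engaged. Site selectivity of protonation is secured by the substrate, because the allylic sulfonyl group inductively deactivates C2=C3 and leaves C6=C7 as the only basic alkene. The cascade stops after one ring because the sulfone is not nucleophilic and its phenyl ring is deactivated toward the cation. The direction of proton loss is not secured by the substrate and rests on the kinetic preference for the ring CH2 seen in protic-acid closures; an exocyclic isomer could still be drawn into the ring by mild acid without touching the stereocentre, whereas loss of the CH proton would erase it. The acid is used in excess because the sulfonyl oxygens compete weakly for tin, and the ligand is recovered on work-up.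

Step 4
Reactants: 6 4-bromo-3-iodophenol
Product: 7 (4-bromo-3-iodophenoxy)triisopropylsilane
Conditions: i-Pr3SiCl, imidazole, DMF, 20 °C
Reagents that add atoms: chlorotriisopropylsilane, CC(C)[Si](Cl)(C(C)C)C(C)C
Why: Imidazole-promoted silylation of the phenol; the bulky triisopropylsilyl ether is chosen because it must survive carbonate bases, an organolithium and an amalgam and then leave under buffered fluoride.

Step 5
Reactants: 7 (4-bromo-3-iodophenoxy)triisopropylsilane; 8 (S)-linalool [(3S)-3,7-dimethylocta-1,6-dien-3-ol]
Product: 9 (1E,3S)-1-[2-bromo-5-(triisopropylsilyloxy)phenyl]-3,7-dimethylocta-1,6-dien-3-ol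
Conditions: Pd(OAc)2 (5 mol %), n-Bu4NCl, NaHCO3, DMF, 50 °C
Reagents that add atoms: none
Why: Heck reaction under ligand-free phase-transfer conditions: zerovalent palladium formed in the flask inserts into C–I much faster than into C–Br, and the aryl group adds to the unsubstituted vinyl carbon of 8. β-Hydride elimination can only go toward the aryl-bearing carbon, because the carbinol carbon has no hydrogen, and gives the E-styrene. The stereocentre is a spectator and the trisubstituted alkene is too hindered to insert.

Step 6
Reactants: 9 (1E,3S)-1-[2-bromo-5-(triisopropylsilyloxy)phenyl]-3,7-dimethylocta-1,6-dien-3-ol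
Product: 10 (1Z,3S)-1-[2-bromo-5-(triisopropylsilyloxy)phenyl]-3,7-dimethylocta-1,6-dien-3-ol
Conditions: Ir(ppy)3 (1 mol %), degassed MeCN, blue LEDs (450 nm), 20 °C
Reagents that add atoms: none
Why: Photocatalytic E-to-Z isomerisation by triplet energy transfer: the planar E-styrene is sensitised and relaxes to either isomer, whereas the Z isomer, twisted out of conjugation by the tertiary carbinol and the ortho bromine, is a poor acceptor and should accumulate. No bond to the stereocentre is broken, and recovered 9 can be resubmitted.

Step 7
Reactants: 10 (1Z,3S)-1-[2-bromo-5-(triisopropylsilyloxy)phenyl]-3,7-dimethylocta-1,6-dien-3-ol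
Product: 11 (2S)-2-methyl-2-(4-methylpent-3-en-1-yl)-6-(triisopropylsilyloxy)-2H-chromene
Conditions: Pd(OAc)2 (3 mol %), t-BuXPhos (2-di-tert-butylphosphino-2',4',6'-triisopropylbiphenyl, 4 mol %), Cs2CO3, toluene, 70 °C
Reagents that add atoms: none
Why: Intramolecular Buchwald–Hartwig C–O coupling: zerovalent palladium inserts into C–Br, the cesium alkoxide binds, and the bulky di-tert-butylbiarylphosphine drives C–O reductive elimination to close the pyran. The tertiary alkoxide has no hydrogen on the carbinol carbon, so β-hydride loss and arene reduction are not available. The O–C2 bond is never broken, so the configuration of 8 is retained.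

Step 8
Reactants: 11 (2S)-2-methyl-2-(4-methylpent-3-en-1-yl)-6-(triisopropylsilyloxy)-2H-chromene
Product: 12 (2E)-2-methyl-5-[(2S)-2-methyl-6-(triisopropylsilyloxy)-2H-chromen-2-yl]pent-2-en-1-ol
Conditions: SeO2 (0.3 equiv), t-BuOOH (3 equiv), salicylic acid (0.1 equiv), CH2Cl2, 0 to 20 °C
Reagents that add atoms: tert-butyl hydroperoxide, CC(C)(C)OO (stoichiometric oxygen source); selenium dioxide, O=[Se]=O (catalytic oxygen carrier)
Why: Riley allylic oxidation (ene reaction, then [2,3]-sigmatropic shift) attacks the more substituted end of the trisubstituted alkene at the methyl group trans to the chain and gives the E-allylic alcohol. C2 of the chromene has no allylic hydrogen, so the ring alkene offers no competing site, and catalytic SeO2 with t-BuOOH limits oxidation beyond the alcohol.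

Step 9
Reactants: 12 (2E)-2-methyl-5-[(2S)-2-methyl-6-(triisopropylsilyloxy)-2H-chromen-2-yl]pent-2-en-1-ol
Product: 13 (2S)-2-[(3E)-5-bromo-4-methylpent-3-en-1-yl]-2-methyl-6-(triisopropylsilyloxy)-2H-chromene
Conditions: CBr4, PPh3, CH2Cl2, 0 °C
Reagents that add atoms: carbon tetrabromide, BrC(Br)(Br)Br
Why: Appel reaction under neutral conditions: the alkoxyphosphonium ion is displaced by bromide (SN2) without allylic transposition and without acid that could open the chromene; the bromide is used directly.

Step 10
Reactants: 5 (S)-α-cyclogeranyl phenyl sulfone; 13 (2S)-2-[(3E)-5-bromo-4-methylpent-3-en-1-yl]-2-methyl-6-(triisopropylsilyloxy)-2H-chromene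
Product: 15 (2S)-2-methyl-2-[(3E)-4-methyl-6-(phenylsulfonyl)-6-[(1S)-2,6,6-trimethylcyclohex-2-en-1-yl]hex-3-en-1-yl]-6-(triisopropylsilyloxy)-2H-chromene (both epimers at the sulfonyl carbon), via lithiated sulfone 14 (not isolated)
Conditions: n-BuLi (1.0 equiv), THF, −78 °C; then 13, DMPU, −78 to −30 °C
Reagents that add atoms: none
Why: Only the CH2 next to sulfur is acidic, so lithiation leaves the ring-A stereocentre alone. SN2 alkylation of the primary allylic bromide by the sulfonyl carbanion is the classical chain coupling of terpenoid synthesis and keeps the E-alkene. The new sulfonyl-bearing centre forms as an epimer mixture, which does not matter because it is removed in step 11.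

Step 11
Reactants: 15 the coupled sulfone (both epimers)
Product: 16 (2S)-2-methyl-2-[(3E)-4-methyl-6-[(1S)-2,6,6-trimethylcyclohex-2-en-1-yl]hex-3-en-1-yl]-6-(triisopropylsilyloxy)-2H-chromene
Conditions: 6% Na(Hg), Na2HPO4, MeOH–THF, −20 °C
Reagents that add atoms: none
Why: Reductive desulfonylation by electron transfer: the arylsulfonyl group accepts electrons, the C–S bond fragments and the carbanion is protonated by methanol, which merges both epimers into one compound. Under cold, buffered conditions the isolated alkenes are inert and the electron-rich chromene styrene unit should be harder to reduce than the aryl sulfone.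

Step 12
Reactants: 16 the triisopropylsilyl ether of the target
Product: 17 (2S)-2-methyl-2-[(3E)-4-methyl-6-[(1S)-2,6,6-trimethylcyclohex-2-en-1-yl]hex-3-en-1-yl]-2H-chromen-6-ol (target, CNP0309797.1)
Conditions: n-Bu4NF, AcOH, THF, 0 °C, argon
Reagents that add atoms: none
Why: Fluoride cleaves the aryl O–Si bond, and acetic acid buffers the phenoxide so that the oxidation-prone chromenol is released under nearly neutral conditions. Neither the tertiary allylic ether nor the ring-A alkene meets acid strong enough to ionise or isomerise it.

## Compound list

1 | geraniol | CC(C)=CCC/C(C)=C/CO | starting material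
2 | geranyl bromide | CC(C)=CCC/C(C)=C/CBr | intermediate
3 | sodium benzenesulfinate | [Na+].[O-]S(=O)c1ccccc1 | starting material
4 | geranyl phenyl sulfone | CC(C)=CCC/C(C)=C/CS(=O)(=O)c1ccccc1 | intermediate
5 | (S)-α-cyclogeranyl phenyl sulfone | CC1=CCCC(C)(C)[C@@H]1CS(=O)(=O)c1ccccc1 | intermediate
6 | 4-bromo-3-iodophenol | Oc1ccc(Br)c(I)c1 | starting material
7 | (4-bromo-3-iodophenoxy)triisopropylsilane | CC(C)[Si](Oc1ccc(Br)c(I)c1)(C(C)C)C(C)C | intermediate
8 | (S)-linalool | C=C[C@@](C)(O)CCC=C(C)C | starting material
9 | (1E,3S)-1-[2-bromo-5-(triisopropylsilyloxy)phenyl]-3,7-dimethylocta-1,6-dien-3-ol | CC(C)=CCC[C@](C)(O)/C=C/c1cc(O[Si](C(C)C)(C(C)C)C(C)C)ccc1Br | intermediate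
10 | (1Z,3S)-1-[2-bromo-5-(triisopropylsilyloxy)phenyl]-3,7-dimethylocta-1,6-dien-3-ol | CC(C)=CCC[C@](C)(O)/C=C\c1cc(O[Si](C(C)C)(C(C)C)C(C)C)ccc1Br | intermediate
11 | (2S)-2-methyl-2-(4-methylpent-3-en-1-yl)-6-(triisopropylsilyloxy)-2H-chromene | CC(C)=CCC[C@@]1(C)C=Cc2cc(O[Si](C(C)C)(C(C)C)C(C)C)ccc2O1 | intermediate
12 | (2E)-2-methyl-5-[(2S)-2-methyl-6-(triisopropylsilyloxy)-2H-chromen-2-yl]pent-2-en-1-ol | OC/C(C)=C/CC[C@@]1(C)C=Cc2cc(O[Si](C(C)C)(C(C)C)C(C)C)ccc2O1 | intermediate
13 | (2S)-2-[(3E)-5-bromo-4-methylpent-3-en-1-yl]-2-methyl-6-(triisopropylsilyloxy)-2H-chromene | BrC/C(C)=C/CC[C@@]1(C)C=Cc2cc(O[Si](C(C)C)(C(C)C)C(C)C)ccc2O1 | intermediate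
14 | lithiated sulfone (5 lithiated at the carbon next to sulfur) | CC1=CCCC(C)(C)[C@@H]1C([Li])S(=O)(=O)c1ccccc1 | intermediate (not isolated)
15 | (2S)-2-methyl-2-[(3E)-4-methyl-6-(phenylsulfonyl)-6-[(1S)-2,6,6-trimethylcyclohex-2-en-1-yl]hex-3-en-1-yl]-6-(triisopropylsilyloxy)-2H-chromene, both epimers at the sulfonyl carbon | CC1=CCCC(C)(C)[C@@H]1C(S(=O)(=O)c1ccccc1)C/C(C)=C/CC[C@@]1(C)C=Cc2cc(O[Si](C(C)C)(C(C)C)C(C)C)ccc2O1 | intermediate
16 | (2S)-2-methyl-2-[(3E)-4-methyl-6-[(1S)-2,6,6-trimethylcyclohex-2-en-1-yl]hex-3-en-1-yl]-6-(triisopropylsilyloxy)-2H-chromene | CC1=CCCC(C)(C)[C@@H]1CC/C(C)=C/CC[C@@]1(C)C=Cc2cc(O[Si](C(C)C)(C(C)C)C(C)C)ccc2O1 | intermediate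
17 | (2S)-2-methyl-2-[(3E)-4-methyl-6-[(1S)-2,6,6-trimethylcyclohex-2-en-1-yl]hex-3-en-1-yl]-2H-chromen-6-ol | CC1=CCCC(C)(C)[C@@H]1CC/C(C)=C/CC[C@@]1(C)C=Cc2cc(O)ccc2O1 | target

## Step count and least certain steps

Total: 12 steps. Longest linear sequence: 9 steps (6 to 17, steps 4 to 12). The ring-A branch (steps 1 to 3) joins at step 10.

**Step 3 (key step).**
- What may go wrong: poor discrimination between the two chair folds, because the chiral counter-ion sits far from the sulfone-bearing alkene; unselective proton loss from the tertiary cation, including loss of the CH proton, which erases the stereocentre; and competition of the sulfonyl oxygens for tin, which weakens the chiral acid. The sense of induction is also unproven.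
- Fallback (known chemistry), from 4 back to 5: close 4 with H2SO4 in AcOH at 0 to 10 °C, the protic-acid closure known for this sulfone, to give racemic α-cyclogeranyl phenyl sulfone F1. Separate its enantiomers by preparative chromatography on a polysaccharide chiral stationary phase. The (S)-enantiomer is 5, and the route resumes at step 10.

**Step 6.**
- What may go wrong: incomplete enrichment of the Z isomer at the photostationary state, and competing photoreduction of the C–Br bond by the excited iridium complex.
- Fallback, from 9 back to 11, without any Z-alkene:
  - Reduce the disubstituted styrene alkene selectively with diimide (2-nitrobenzenesulfonylhydrazide, Et3N, CH2Cl2); the trisubstituted alkene reacts far more slowly and C–Br is inert. This gives (3S)-1-[2-bromo-5-(triisopropylsilyloxy)phenyl]-3,7-dimethyloct-6-en-3-ol F2.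
  - Close the ether under the conditions of step 7, which is best established for a saturated tether, to give (2S)-2-methyl-2-(4-methylpent-3-en-1-yl)-6-(triisopropylsilyloxy)chromane F3.
  - Dehydrogenate C3–C4 with DDQ in hot dioxane, a known conversion of 6-oxygenated 2,2-dialkylchromans into 2H-chromenes, to reach 11.

**Step 7.**
- What may go wrong: slow C–O reductive elimination from the hindered tertiary allylic alkoxide, which lets hydrodebromination or palladium-mediated return of the alkene to the E form take over.
- Fallback, from 10 back to 11, without a transition metal: treat 10 with LiTMP (3 equiv) in THF at −78 to 0 °C. The alkoxide forms first, and deprotonation ortho to bromine with loss of bromide then gives the aryne alkoxide lithium (1Z,3S)-1-[2,3-didehydro-5-(triisopropylsilyloxy)phenyl]-3,7-dimethylocta-1,6-dien-3-olate F4. Its tethered alkoxide adds to the aryne carbon that carried bromine; the Z-alkene enforces the six-membered ring. Protonation of the aryl anion gives 11.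

**Step 11.**
- What may go wrong: electron transfer to the chromene, with saturation of C3=C4 or reductive opening of the allylic aryl ether in competition with C–S cleavage.
- Fallback, from 8 and 14 (made from 5 as in step 10) back to 16, with sulfur removed before arene and pyran exist:
  - Oxidise 8 at its E-methyl group (SeO2, t-BuOOH) to (2E,6S)-2,6-dimethylocta-2,7-diene-1,6-diol F5.
  - Convert only its primary allylic hydroxyl (CBr4, PPh3) into (3S,6E)-8-bromo-3,7-dimethylocta-1,6-dien-3-ol F6.
  - Add F6 to two equivalents of 14; one acts as base for the tertiary hydroxyl and is recovered as 5. This gives (3S,6E)-3,7-dimethyl-9-(phenylsulfonyl)-9-[(1S)-2,6,6-trimethylcyclohex-2-en-1-yl]nona-1,6-dien-3-ol F7.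
  - Remove sulfur with Na(Hg) in buffered MeOH to give (3S,6E)-3,7-dimethyl-9-[(1S)-2,6,6-trimethylcyclohex-2-en-1-yl]nona-1,6-dien-3-ol F8.
  - Arylate with 7 as in step 5 to give (1E,3S,6E)-1-[2-bromo-5-(triisopropylsilyloxy)phenyl]-3,7-dimethyl-9-[(1S)-2,6,6-trimethylcyclohex-2-en-1-yl]nona-1,6-dien-3-ol F9.
  - Isomerise as in step 6 to (1Z,3S,6E)-1-[2-bromo-5-(triisopropylsilyloxy)phenyl]-3,7-dimethyl-9-[(1S)-2,6,6-trimethylcyclohex-2-en-1-yl]nona-1,6-dien-3-ol F10.
  - Close the pyran as in step 7 to reach 16.

## Further compounds

F1 | step 3 | racemic α-cyclogeranyl phenyl sulfone | CC1=CCCC(C)(C)C1CS(=O)(=O)c1ccccc1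
F2 | step 6 | (3S)-1-[2-bromo-5-(triisopropylsilyloxy)phenyl]-3,7-dimethyloct-6-en-3-ol | CC(C)=CCC[C@](C)(O)CCc1cc(O[Si](C(C)C)(C(C)C)C(C)C)ccc1Br
F3 | step 6 | (2S)-2-methyl-2-(4-methylpent-3-en-1-yl)-6-(triisopropylsilyloxy)chromane | CC(C)=CCC[C@@]1(C)CCc2cc(O[Si](C(C)C)(C(C)C)C(C)C)ccc2O1
F4 | step 7 | lithium (1Z,3S)-1-[2,3-didehydro-5-(triisopropylsilyloxy)phenyl]-3,7-dimethylocta-1,6-dien-3-olate (aryne alkoxide) | CC(C)=CCC[C@](C)([O-])/C=C\C1=CC(O[Si](C(C)C)(C(C)C)C(C)C)=CC#C1.[Li+]
F5 | step 11 | (2E,6S)-2,6-dimethylocta-2,7-diene-1,6-diol | C=C[C@@](C)(O)CC/C=C(\C)CO
F6 | step 11 | (3S,6E)-8-bromo-3,7-dimethylocta-1,6-dien-3-ol | C=C[C@@](C)(O)CC/C=C(\C)CBr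
F7 | step 11 | (3S,6E)-3,7-dimethyl-9-(phenylsulfonyl)-9-[(1S)-2,6,6-trimethylcyclohex-2-en-1-yl]nona-1,6-dien-3-ol, both epimers at C9 | CC1=CCCC(C)(C)[C@@H]1C(S(=O)(=O)c1ccccc1)C/C(C)=C/CC[C@](C)(O)C=C
F8 | step 11 | (3S,6E)-3,7-dimethyl-9-[(1S)-2,6,6-trimethylcyclohex-2-en-1-yl]nona-1,6-dien-3-ol | CC1=CCCC(C)(C)[C@@H]1CC/C(C)=C/CC[C@](C)(O)C=C
F9 | step 11 | (1E,3S,6E)-1-[2-bromo-5-(triisopropylsilyloxy)phenyl]-3,7-dimethyl-9-[(1S)-2,6,6-trimethylcyclohex-2-en-1-yl]nona-1,6-dien-3-ol | CC1=CCCC(C)(C)[C@@H]1CC/C(C)=C/CC[C@](C)(O)/C=C/c1cc(O[Si](C(C)C)(C(C)C)C(C)C)ccc1Br
F10 | step 11 | (1Z,3S,6E)-1-[2-bromo-5-(triisopropylsilyloxy)phenyl]-3,7-dimethyl-9-[(1S)-2,6,6-trimethylcyclohex-2-en-1-yl]nona-1,6-dien-3-ol | CC1=CCCC(C)(C)[C@@H]1CC/C(C)=C/CC[C@](C)(O)/C=C\c1cc(O[Si](C(C)C)(C(C)C)C(C)C)ccc1Br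
A1 | alternative 1 | (2S)-2-[2-(tert-butyldimethylsilyloxy)ethyl]-2-methyl-6-(triisopropylsilyloxy)-2H-chromene | CC(C)(C)[Si](C)(C)OCC[C@@]1(C)C=Cc2cc(O[Si](C(C)C)(C(C)C)C(C)C)ccc2O1
A2 | alternative 1 | tert-butyldimethyl{[(3S)-3-methyl-3-[4-(triisopropylsilyloxy)phenoxy]pent-4-yn-1-yl]oxy}silane | C#C[C@](C)(CCO[Si](C)(C)C(C)(C)C)Oc1ccc(O[Si](C(C)C)(C(C)C)C(C)C)cc1
A3 | alternative 1 | (2S)-2-(2-iodoethyl)-2-methyl-6-(triisopropylsilyloxy)-2H-chromene | ICC[C@@]1(C)C=Cc2cc(O[Si](C(C)C)(C(C)C)C(C)C)ccc2O1
A4 | alternative 1 | (6S)-6-[(3E)-4-iodo-3-methylbut-3-en-1-yl]-1,5,5-trimethylcyclohex-1-ene | CC1=CCCC(C)(C)[C@@H]1CC/C(C)=C/I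
A5 | alternative 2 | methyl (4E)-2-acetyl-5-methyl-7-(phenylsulfonyl)-7-[(1S)-2,6,6-trimethylcyclohex-2-en-1-yl]hept-4-enoate | CC1=CCCC(C)(C)[C@@H]1C(S(=O)(=O)c1ccccc1)C/C(C)=C/CC(C(C)=O)C(=O)OC
A6 | alternative 2 | (2E)-4-chloro-3-methylbut-2-en-1-yl acetate | CC(=O)OC/C=C(\C)CCl
A7 | alternative 2 | methyl acetoacetate | COC(=O)CC(C)=O
A8 | alternative 2 | (5E)-6-methyl-8-[(1S)-2,6,6-trimethylcyclohex-2-en-1-yl]oct-5-en-2-one | CC1=CCCC(C)(C)[C@@H]1CC/C(C)=C/CCC(C)=O
A9 | alternative 3 | tert-butyldimethylsilyl ether of the target | CC1=CCCC(C)(C)[C@@H]1CC/C(C)=C/CC[C@@]1(C)C=Cc2cc(O[Si](C)(C)C(C)(C)C)ccc2O1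
A10 | alternative 3 | (1Z,3S,6E)-1-[2-bromo-5-(tert-butyldimethylsilyloxy)phenyl]-3,7-dimethyl-9-[(1S)-2,6,6-trimethylcyclohex-2-en-1-yl]nona-1,6-dien-3-ol | CC1=CCCC(C)(C)[C@@H]1CC/C(C)=C/CC[C@](C)(O)/C=C\c1cc(O[Si](C)(C)C(C)(C)C)ccc1Br
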